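The easy step here is intermediate → target, first order with a half-life of 1.7 min, so I began with it.

- grey: substrate 0.13 M (in portions, 4); partner 0.143 M; time 50 min; the portions of substrate follow each other after 10 s, the first at the start
- amber: substrate 0.13 M (in portions, 4); partner 0.143 M; time 120 min; the portions of substrate follow each other after 10 s, the first at the start

    substrate + partner → intermediate (k1 = 0.011 /M/s)
    intermediate → target (k2 = 0.0067 /s)
    2 substrate → self-condensation product A (k3 = 0.27 /M/s)
    substrate + target → side product (k4 = 0.029 /M/s)
    2 substrate → self-condensation product B (k5 = 3.4 × 10⁻⁵ /M/s)

- a species is counted by the substrate in it: one self-condensation product A or side product or self-condensation product B counts as two
- two of one species on the left: rate k times its square, two consumed each time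
- run time (grey): 50 min

- which of these there is most of at the end, counted by the substrate in it, grey (intermediate / substrate / target / side product)
- which of these there is most of at the end, counted by the substrate in it, amber (intermediate / substrate / target / side product)
- how much there is at the end of the one of these that leads, in percent of the substrate charged: grey
- how much there is at the end of the one of these that leads, in percent of the substrate charged: amber

I counted turnovers. With just the capture of substrate by partner and that easy step, and partner held at its charge (pseudo-first-order), substrate had a half-life of 7.3 min. Grey's 50 min holds 6.85 of those, so this reckoning pointed towards target near the whole charge, more slowly as partner was used.

Then I added self-condensation to A. At full charge it removes substrate at 0.0702 /s, against 0.00157 /s for capture, a race ratio of 44.6. Integrating both losses gave the captured share, the part of a single charge that meets partner before it meets itself, which is the natural logarithm of one plus the race ratio, divided by that ratio: 8.56%. That uses 7.78% of the partner, so holding c(partner) fixed was fair. Time does not enter the share, so I gave grey and amber the same figure.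

Next came the side step. The captured share implies a substrate exposure on which a target molecule present from the start makes 0.205 turnovers, but target arrives late, so I expected a small loss. The portions end after 30.0 s, which is longer than the 14.2 s first half-life of self-condensation at full charge, so I expected a little more capture than the share says. Self-condensation to B has a constant far smaller than the one for A, and I dropped it. I left these corrections unreckoned and committed to target at about 8.56% in both flasks.

The forecast named target in grey and target in amber, at 8.3% and 8.3%, a little below my figure, and added: “Amber barely changes, since nothing remains to react.”

The simulation gave target in grey at 8.34% and target in amber at 8.35%. Grey held 1.09% of side product, and each one counts two substrate, one of them from target. So 8.88% had passed through the intermediate in grey, against the share of 8.56%. Grey had 0.013% of its substrate left and 92% of its partner. At ten times its time, 500 min, grey's target stood at 8.35%, a rise of 0.010 percentage points, and at ten times its own time, 1200 min, amber's stood at 8.35%, as at its end.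

A neighbour of amber took 0.33 M of substrate, which makes the race ratio 113 and the share 4.18%. Computed, it gave target at 4.28% and side product at 0.665%, so 4.61% had passed through the intermediate.

The constants are made up, and the outcome is calculated.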